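A small charge of free enzyme, 0.16 µM in most of these flasks, has to make the target, so ask first how much work it does before it dies.

| flask | starting material | second substrate | free enzyme | temperature | remark | time |
|---|---|---|---|---|---|---|
| midnight | 20 mM (in portions, 2) | 16 mM | 0.13 µM | 0 °C | run made earlier; portions every 8.0 h |  |
| summer | 20 mM (in portions, 2) | 16 mM | 0.37 µM | 25 °C | run made earlier; portions every 8.0 h |  |
| spring | 20 mM (in portions, 2) | 9.9 mM | 0.16 µM | 0 °C | run made earlier; portions every 8.0 h |  |
| zeta | 20 mM (in portions, 2) | 25.0 mM | 0.16 µM | 5 °C | the portions of starting material follow each other after 8.0 h, the first at the start | 3.0 d |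
| epsilon | 20 mM (in portions, 2) | 4.00 mM | 0.16 µM | 45 °C | the portions of starting material follow each other after 30 h, the first at the start | 3.0 d |
| theta | 20 mM (in portions, 2) | 8.00 mM | 0.16 µM | 5 °C | the portions of starting material follow each other after 8.0 h, the first at the start | 3.0 d |
| beta | 20 mM (in portions, 2) | 16.0 mM | 0.16 µM | 5 °C | the portions of starting material follow each other after 8.0 h, the first at the start | 3.0 d |
| eta | 80 mM (in portions, 2) | 16.0 mM | 0.16 µM | 5 °C | the portions of starting material follow each other after 8.0 h, the first at the start | 3.0 d |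
| delta | 20 mM (in portions, 2) | 16.0 mM | 0.60 µM | 5 °C | the portions of starting material follow each other after 8.0 h, the first at the start | 3.0 d |

| run | time / h | target / % | starting material / % |
|---|---|---|---|
| midnight | 3.00 | 7 | 43 |
| midnight | 4.00 | 11 | 42 |
| midnight | 6.00 | 10 | 37 |
| midnight | 10.0 | 19 | 81 |
| midnight | 15.0 | 27 | 72 |
| midnight | 25.0 | 38 | 66 |
| midnight | 40.0 | 49 | 52 |
| summer | 2.00 | 20 | 32 |
| summer | 4.00 | 18 | 31 |
| summer | 6.00 | 20 | 32 |
| summer | 8.00 | 22 | 28 |
| summer | 10.0 | 19 | 79 |
| summer | 12.0 | 21 | 80 |
| summer | 15.0 | 21 | 78 |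
| spring | 8.00 | 15 | 35 |
| spring | 15.0 | 21 | 76 |
| spring | 20.0 | 26 | 75 |
| spring | 30.0 | 29 | 73 |
| spring | 40.0 | 34 | 66 |

(scatter of a reading: 1.5 percentage points)

* the flasks put in order of amount of target, in percent of the starting material charged, best first, at 3.0 d (zeta / epsilon / theta / beta / eta / delta)
* the amount of target, in percent of the starting material charged of the flask you put first, at 3.0 d
* the amount of target, in percent of the starting material charged of the flask you put last, at 3.0 d



In the summer run the target stands at 21 % at 15.0 h, and the second portion adds none, which looks like catalyst deactivation. So I count each target as one second substrate used, and I take the logarithm of the second substrate's charge over what remains, divided by the enzyme.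

The midnight run gives 2.09 µM⁻¹ at 10.0 h, 4.96 µM⁻¹ at 25.0 h and 7.29 µM⁻¹ at 40.0 h. The spring run, with other charges, gives 7.26 µM⁻¹ at 40.0 h, close to the midnight value, so one curve serves both.

Those midnight steps cover equal times and shrink, and if they go on shrinking by the same ratio, they sum to a lifetime capacity of 17.5 µM⁻¹. The summer plateau gives 0.823 µM⁻¹. Taking the logarithm as straight in temperature, you get 9.49 µM⁻¹ at 5 °C and 0.0713 µM⁻¹ at 45 °C.

Multiply capacity by enzyme and you have my one number, the reach, 1.52: the logarithm of how far the enzyme's life cuts down the second substrate. It leaves 21.9 % of that charge, and the target is the used part times the ratio of second substrate to starting material.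

My reckoning gives zeta 97.6 %, delta 79.7 %, beta 62.5 %, theta 31.2 %, eta 15.6 % and epsilon 0.227 %.

Is one number enough? Going round once more, zeta's answer would leave 2.40 % of the starting material, less than the lowest reading in the runs that fed the number, the summer run's 28 % at 8.00 h. So I hold zeta's figure as too high.

The forecast gives the order zeta > delta > beta > theta > eta > epsilon, with 82 % on top (range 72 % to 92 %) and 0.4 % last (range 0.1 % to 1.5 %), saying “so this is inactivation, not equilibrium”. Its order is mine, but its top lies below my 97.6 %.

The flasks give zeta > delta > beta > theta > eta > epsilon, with 89.2 % first and 0.234 % last.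

    first complex ⇌ loaded enzyme + first product (K = 0.0370 M, k = 53000 h⁻¹, Ea = 62.0 kJ mol⁻¹, ΔH = −42.0 kJ mol⁻¹)
    2 loaded enzyme → spent catalyst (k = 3.60 × 10⁶ M⁻¹ h⁻¹, Ea = 37.0 kJ mol⁻¹)
    starting material + free enzyme ⇌ first complex (K = 30.0 M⁻¹, k = 2.50 × 10⁶ M⁻¹ h⁻¹, Ea = 42.0 kJ mol⁻¹, ΔH = −20.0 kJ mol⁻¹)
    free enzyme → unfolded enzyme (k = 0.00190 h⁻¹, Ea = 219 kJ mol⁻¹)
    second substrate + loaded enzyme ⇌ second complex (K = 28.0 M⁻¹, k = 14000 M⁻¹ s⁻¹, Ea = 34.0 kJ mol⁻¹, ΔH = −18.0 kJ mol⁻¹)
    second complex → free enzyme + target (k = 55000 h⁻¹, Ea = 55.0 kJ mol⁻¹)
    (constants at 5 °C)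

The reach of 1.52 promised zeta 21.9 % of its second substrate left, and zeta holds 29 % at 3.00 d. Now take the neighbour of zeta charged with 10 mM of second substrate, the rest held, so 0.500 equiv to starting material. The same reach gives it 39.1 % of target. That neighbour gives 38.0 %, with 24 % of its second substrate and 62 % of its starting material left.

Readings and results come from a simulation from invented constants; the scatter is artificial.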